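**Strategy.** Everything rests on cutting the C2–C1' bond between ring C and ring B. C2, the only stereocentre, is the β-carbon of the C4 ketone, so a chiral divalent-palladium catalyst can add a ring B boronic acid across the C2=C3 bond of a chromone, attaching the aryl group and fixing (2S) in one operation. The precursor is a 6-farnesyl-5,7-bis(methoxymethoxy)chromone. Its substitution pattern is secured by symmetry: the farnesyl chain is introduced between two equivalent ethers of a phloroglucinol derivative, and ring C is then closed through the oxygen para to that chain, which becomes O1.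

Key step: step 10

Abbreviations: farnesyl = (2E,6E)-3,7,11-trimethyldodeca-2,6,10-trien-1-yl; MOM = methoxymethyl; TIPS = triisopropylsilyl.

Assumption: the (R)-configured tert-butyl pyridine-oxazoline ligand is taken to direct the aryl group to the C2 face that gives (2S), by analogy with the sense of induction expected for simple chromones with the (S)-ligand; a trial run on the parent chromone would confirm the choice of antipode, and the other antipode is used if it shows the opposite sense.

Step 1
Reactants: 1 phloroglucinol
Product: 2 5-(triisopropylsilyloxy)benzene-1,3-diol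
Conditions: 1 (3 equiv), TIPSCl (1 equiv), imidazole (1.5 equiv), DMF, 0 °C → rt
Reagents that add atoms: triisopropylsilyl chloride, CC(C)[Si](Cl)(C(C)C)C(C)C
Why: Imidazole-promoted O-silylation of a phenol; keeping the chlorosilane limiting against a threefold excess of the triol should channel it into the mono-ether, and the very polar unreacted triol is removed by aqueous wash and a silica plug.

Step 2
Reactants: 2 5-(triisopropylsilyloxy)benzene-1,3-diol
Product: 3 1,3-bis(methoxymethoxy)-5-(triisopropylsilyloxy)benzene
Conditions: MOMCl (3 equiv), iPr2NEt (4 equiv), CH2Cl2, 0 °C → rt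
Reagents that add atoms: chloromethyl methyl ether, COCCl
Why: Base-mediated O-alkylation (acetal formation) of the two remaining phenols should proceed cleanly, the bulky aryl TIPS ether being inert to the amine base.

Step 3
Reactants: 3 1,3-bis(methoxymethoxy)-5-(triisopropylsilyloxy)benzene; 4 (2E,6E)-farnesyl bromide
Product: 7 2-farnesyl-1,3-bis(methoxymethoxy)-5-(triisopropylsilyloxy)benzene, via aryllithium 5 (not isolated), via arylcopper 6 (not isolated)
Conditions: n-BuLi (1.2 equiv), THF, 0 °C → rt; CuBr·SMe2 (1.2 equiv), −40 °C; 4 (1.3 equiv), −40 → 0 °C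
Reagents that add atoms: none
Why: Directed ortho-metalation should occur only at C2, the one position flanked by two chelating MOM ethers, and the arylcopper formed on transmetalation should substitute the primary allylic bromide at its α-carbon (SN2), which keeps the chain linear and both E olefins intact.

Step 4
Reactants: 7 2-farnesyl-1,3-bis(methoxymethoxy)-5-(triisopropylsilyloxy)benzene
Product: 8 4-farnesyl-3,5-bis(methoxymethoxy)phenol
Conditions: TBAF (1.2 equiv), AcOH (1.2 equiv), THF, 0 °C → rt
Reagents that add atoms: none
Why: Fluoride-driven cleavage of the aryl silyl ether (formation of the strong Si–F bond) should be fast, the acetic acid buffer keeping the electron-rich phenoxide protonated, while MOM ethers and olefins are untouched.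

Step 5
Reactants: 8 4-farnesyl-3,5-bis(methoxymethoxy)phenol
Product: 10 3-farnesyl-6-hydroxy-2,4-bis(methoxymethoxy)benzaldehyde, via hydroxymethyl phenol 9 (not isolated)
Conditions: MgCl2 (anhydrous, 2 equiv), Et3N (4 equiv), (CH2O)n (6 equiv), THF, 65 °C; cold aq. citric acid work-up
Reagents that add atoms: paraformaldehyde (reacts as formaldehyde), C=O
Why: Casnati–Skattebøl ortho-formylation, in which the magnesium phenoxide delivers coordinated formaldehyde to the ortho carbon, the two ortho positions are equivalent by the mirror plane of 8, and the hydroxymethyl intermediate is oxidised in the flask by hydride transfer to a second formaldehyde under basic conditions that the MOM ethers tolerate.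

Step 6
Reactants: 10 3-farnesyl-6-hydroxy-2,4-bis(methoxymethoxy)benzaldehyde; 11 ethynylmagnesium bromide
Product: 12 rac-1-[3-farnesyl-6-hydroxy-2,4-bis(methoxymethoxy)phenyl]prop-2-yn-1-ol
Conditions: 11 (3 equiv, 0.5 M in THF), THF, 0 °C → rt; sat. aq. NH4Cl; crude product used directly
Reagents that add atoms: none
Why: 1,2-Addition of the alkynyl Grignard reagent to the aldehyde, one equivalent being consumed by the phenol, should give the propargylic alcohol, whose new carbinol centre is formed racemic and is erased in the next step.

Step 7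
Reactants: 12 rac-1-[3-farnesyl-6-hydroxy-2,4-bis(methoxymethoxy)phenyl]prop-2-yn-1-ol
Product: 14 6-farnesyl-5,7-bis(methoxymethoxy)-4H-chromen-4-one, via ynone 13 (not isolated)
Conditions: MnO2 (activated, 15 equiv), CH2Cl2, rt; filtration through Celite; K2CO3 (0.2 equiv), acetone, rt
Reagents that add atoms: none
Why: MnO2 oxidation of the benzylic and propargylic alcohol should give the o-hydroxyaryl ynone, whose phenoxide then adds to the unsubstituted alkyne terminus in a 6-endo-dig oxa-Michael closure that builds ring C, the ring oxygen being the one para to the farnesyl group.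

Step 8
Reactants: 15 5-bromoresorcinol
Product: 16 1-bromo-3,5-bis(methoxymethoxy)benzene
Conditions: MOMCl (3 equiv), iPr2NEt (4 equiv), CH2Cl2, 0 °C → rt
Reagents that add atoms: chloromethyl methyl ether, COCCl
Why: Base-mediated O-alkylation of both phenols with MOMCl should give the bis-acetal, the aryl bromide being inert.

Step 9
Reactants: 16 1-bromo-3,5-bis(methoxymethoxy)benzene
Product: 19 [3,5-bis(methoxymethoxy)phenyl]boronic acid, via aryllithium 17 (not isolated), via lithium borate 18 (not isolated)
Conditions: n-BuLi (1.1 equiv), THF, −78 °C; B(OiPr)3 (1.5 equiv), −78 °C → rt; aq. NH4Cl (pH about 6)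
Reagents that add atoms: triisopropyl borate, CC(C)OB(OC(C)C)OC(C)C; water, O
Why: Bromine–lithium exchange at −78 °C should outpace deprotonation next to the MOM ethers, the aryllithium is trapped by the borate ester as an ate complex, and hydrolysis near neutral pH should release the boronic acid without touching the MOM ethers.

Step 10
Reactants: 14 6-farnesyl-5,7-bis(methoxymethoxy)-4H-chromen-4-one; 19 [3,5-bis(methoxymethoxy)phenyl]boronic acid
Product: 20 (2S)-2-[3,5-bis(methoxymethoxy)phenyl]-6-farnesyl-5,7-bis(methoxymethoxy)chroman-4-one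
Conditions: 19 (2 equiv), Pd(OCOCF3)2 (10 mol %), (R)-4-tert-butyl-2-(pyridin-2-yl)-4,5-dihydrooxazole (12 mol %), NH4PF6 (30 mol %), H2O (5 equiv), ClCH2CH2Cl, 50 °C
Reagents that add atoms: none
Why: The arylboronic acid transmetalates to the cationic, ligand-bound divalent palladium, the chromone C2=C3 bond inserts syn into the aryl–palladium bond (forming C2–C1' in the enantio-determining step), and water protonates the resulting C3 palladium enolate, so the metal never changes oxidation state. The closest known reaction type is the palladium-catalysed asymmetric conjugate addition of arylboronic acids to cyclic enones and chromones with pyridine-oxazoline ligands, applied here to a more electron-rich chromone. No ring closes; ring C is already in place and only its C2=C3 bond becomes saturated. The C2 stereocentre is controlled by the tert-butyl group of the (R)-ligand, which shields one face of the flat coordinated chromone so that the aryl group is delivered to the face giving (2S). The step needs chemoselectivity for the enone over the three farnesyl olefins, secured because the unsubstituted, carbonyl-polarised C2=C3 bond inserts far faster than unactivated trisubstituted alkenes remote from the reacting carbon. It also needs the product to resist flavone formation and ring opening, secured by the anti relationship of H-2 and palladium after syn insertion and by the base-free medium, which also spares the MOM ethers.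

Step 11
Reactants: 20 (2S)-2-[3,5-bis(methoxymethoxy)phenyl]-6-farnesyl-5,7-bis(methoxymethoxy)chroman-4-one
Product: 21 (2S)-2-(3,5-dihydroxyphenyl)-6-farnesyl-5,7-dihydroxychroman-4-one (target)
Conditions: HCl (3 M aq., 10 equiv), MeOH/THF, 40 °C, stopped at full conversion; NaHCO3 quench
Reagents that add atoms: none
Why: Acid-catalysed acetal exchange with methanol should strip all four aryl MOM ethers as dimethoxymethane, the chelated C5 ether going first; without base ring C does not open to the chalcone so C2 keeps its configuration, and the low temperature and short exposure limit protonation of the farnesyl olefins.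

**Compound list**

1 | phloroglucinol | Oc1cc(O)cc(O)c1 | starting material
2 | 5-(triisopropylsilyloxy)benzene-1,3-diol | CC(C)[Si](Oc1cc(O)cc(O)c1)(C(C)C)C(C)C | intermediate
3 | 1,3-bis(methoxymethoxy)-5-(triisopropylsilyloxy)benzene | COCOc1cc(OCOC)cc(O[Si](C(C)C)(C(C)C)C(C)C)c1 | intermediate
4 | (2E,6E)-farnesyl bromide | CC(C)=CCC/C(C)=C/CC/C(C)=C/CBr | starting material
5 | [2,6-bis(methoxymethoxy)-4-(triisopropylsilyloxy)phenyl]lithium (not isolated) | [Li]c1c(OCOC)cc(O[Si](C(C)C)(C(C)C)C(C)C)cc1OCOC | intermediate
6 | [2,6-bis(methoxymethoxy)-4-(triisopropylsilyloxy)phenyl]copper (not isolated) | [Cu]c1c(OCOC)cc(O[Si](C(C)C)(C(C)C)C(C)C)cc1OCOC | intermediate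
7 | 2-farnesyl-1,3-bis(methoxymethoxy)-5-(triisopropylsilyloxy)benzene | CC(C)=CCC/C(C)=C/CC/C(C)=C/Cc1c(OCOC)cc(O[Si](C(C)C)(C(C)C)C(C)C)cc1OCOC | intermediate
8 | 4-farnesyl-3,5-bis(methoxymethoxy)phenol | CC(C)=CCC/C(C)=C/CC/C(C)=C/Cc1c(OCOC)cc(O)cc1OCOC | intermediate
9 | 4-farnesyl-2-(hydroxymethyl)-3,5-bis(methoxymethoxy)phenol, present as its magnesium phenoxide (not isolated) | CC(C)=CCC/C(C)=C/CC/C(C)=C/Cc1c(OCOC)cc(O)c(CO)c1OCOC | intermediate
10 | 3-farnesyl-6-hydroxy-2,4-bis(methoxymethoxy)benzaldehyde | CC(C)=CCC/C(C)=C/CC/C(C)=C/Cc1c(OCOC)cc(O)c(C=O)c1OCOC | intermediate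
11 | ethynylmagnesium bromide | C#C[Mg]Br | starting material
12 | rac-1-[3-farnesyl-6-hydroxy-2,4-bis(methoxymethoxy)phenyl]prop-2-yn-1-ol | CC(C)=CCC/C(C)=C/CC/C(C)=C/Cc1c(OCOC)cc(O)c(C(O)C#C)c1OCOC | intermediate
13 | 1-[3-farnesyl-6-hydroxy-2,4-bis(methoxymethoxy)phenyl]prop-2-yn-1-one (not isolated) | CC(C)=CCC/C(C)=C/CC/C(C)=C/Cc1c(OCOC)cc(O)c(C(=O)C#C)c1OCOC | intermediate
14 | 6-farnesyl-5,7-bis(methoxymethoxy)-4H-chromen-4-one | CC(C)=CCC/C(C)=C/CC/C(C)=C/Cc1c(OCOC)cc2occc(=O)c2c1OCOC | intermediate
15 | 5-bromoresorcinol | Oc1cc(O)cc(Br)c1 | starting material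
16 | 1-bromo-3,5-bis(methoxymethoxy)benzene | COCOc1cc(Br)cc(OCOC)c1 | intermediate
17 | [3,5-bis(methoxymethoxy)phenyl]lithium (not isolated) | [Li]c1cc(OCOC)cc(OCOC)c1 | intermediate
18 | lithium [3,5-bis(methoxymethoxy)phenyl]tri(isopropoxy)borate (not isolated) | CC(C)O[B-](OC(C)C)(OC(C)C)c1cc(OCOC)cc(OCOC)c1.[Li+] | intermediate
19 | [3,5-bis(methoxymethoxy)phenyl]boronic acid | COCOc1cc(OCOC)cc(B(O)O)c1 | intermediate
20 | (2S)-2-[3,5-bis(methoxymethoxy)phenyl]-6-farnesyl-5,7-bis(methoxymethoxy)chroman-4-one | CC(C)=CCC/C(C)=C/CC/C(C)=C/Cc1c(OCOC)cc2c(c1OCOC)C(=O)C[C@@H](c1cc(OCOC)cc(OCOC)c1)O2 | intermediate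
21 | (2S)-2-(3,5-dihydroxyphenyl)-6-farnesyl-5,7-dihydroxychroman-4-one | CC(C)=CCC/C(C)=C/CC/C(C)=C/Cc1c(O)cc2c(c1O)C(=O)C[C@@H](c1cc(O)cc(O)c1)O2 | target

**Step count.** Total: 11 steps. Longest linear sequence: 9 steps (steps 1 to 7, then 10 and 11); steps 8 and 9 form the short ring B branch.

**Steps most likely to fail**

Step 10. Insertion into the electron-rich 5,7-dioxygenated chromone may be slow, so that protodeboronation and homocoupling consume the boronic acid, or the facial discrimination may fall short of that seen with simple chromones. The fallback separates bond formation from stereocontrol. It sets out from 14 and 19, which would be joined with the more reactive achiral catalyst Pd(OCOCF3)2/2,2'-bipyridine (divalent palladium) in THF/AcOH/H2O at 60 °C to give the racemic flavanone rac-2-[3,5-bis(methoxymethoxy)phenyl]-6-farnesyl-5,7-bis(methoxymethoxy)chroman-4-one F1. A kinetic resolution by asymmetric transfer hydrogenation follows, with RuCl(p-cymene)[(R,R)-TsDPEN] (divalent ruthenium, the antipode expected to reduce the (2R) ketone faster) and HCO2H/Et3N, stopped near half conversion. This should turn the unwanted enantiomer into the cis alcohol (2R,4R)-2-[3,5-bis(methoxymethoxy)phenyl]-6-farnesyl-5,7-bis(methoxymethoxy)chroman-4-ol F2, which is removed by chromatography. The unreduced ketone is 20, where the route is rejoined.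

Step 11. Protonation of the farnesyl olefin nearest the ring may trigger cyclisation onto the freed C7 or C5 hydroxyl (chroman formation), HCl or methanol may add across the trisubstituted olefins, and long exposure to acid may open ring C reversibly and erode the configuration at C2. The fallback replaces protic acetal cleavage by an aprotic exchange of protecting groups. It sets out from 20, which would be treated with TMSOTf and 2,2'-bipyridyl in MeCN at 0 °C, a buffered medium without free acid that transfers each MOM group to the pyridine base and leaves (2S)-6-farnesyl-5,7-bis(trimethylsilyloxy)-2-[3,5-bis(trimethylsilyloxy)phenyl]chroman-4-one F3. The labile aryl silyl ethers would then be solvolysed with water at neutral pH, which returns to the route at 21.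

Step 7. The terminal ynone may oligomerise before it cyclises, or the phenoxide may close at the α-carbon in a 5-exo mode instead of the 6-endo mode. The fallback builds ring C through an enaminone and avoids the ynone altogether. It sets out from aldehyde 10, to which MeMgBr (3 equiv, THF, 0 °C) would add to give rac-1-[3-farnesyl-6-hydroxy-2,4-bis(methoxymethoxy)phenyl]ethanol F4. MnO2 in CH2Cl2 would oxidise this to 1-[3-farnesyl-6-hydroxy-2,4-bis(methoxymethoxy)phenyl]ethanone F5. Heating with N,N-dimethylformamide dimethyl acetal in toluene at 80 °C would give (E)-3-(dimethylamino)-1-[3-farnesyl-6-hydroxy-2,4-bis(methoxymethoxy)phenyl]prop-2-en-1-one F6. Gentle acid (AcOH in CH2Cl2, 40 °C) would close F6 by addition of the phenol and loss of dimethylamine, which returns to the route at chromone 14.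

**Further compounds**

F1 | step 10 | rac-2-[3,5-bis(methoxymethoxy)phenyl]-6-farnesyl-5,7-bis(methoxymethoxy)chroman-4-one | CC(C)=CCC/C(C)=C/CC/C(C)=C/Cc1c(OCOC)cc2c(c1OCOC)C(=O)CC(c1cc(OCOC)cc(OCOC)c1)O2
F2 | step 10 | (2R,4R)-2-[3,5-bis(methoxymethoxy)phenyl]-6-farnesyl-5,7-bis(methoxymethoxy)chroman-4-ol | CC(C)=CCC/C(C)=C/CC/C(C)=C/Cc1c(OCOC)cc2c(c1OCOC)[C@H](O)C[C@H](c1cc(OCOC)cc(OCOC)c1)O2
F3 | step 11 | (2S)-6-farnesyl-5,7-bis(trimethylsilyloxy)-2-[3,5-bis(trimethylsilyloxy)phenyl]chroman-4-one | CC(C)=CCC/C(C)=C/CC/C(C)=C/Cc1c(O[Si](C)(C)C)cc2c(c1O[Si](C)(C)C)C(=O)C[C@@H](c1cc(O[Si](C)(C)C)cc(O[Si](C)(C)C)c1)O2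
F4 | step 7 | rac-1-[3-farnesyl-6-hydroxy-2,4-bis(methoxymethoxy)phenyl]ethanol | CC(C)=CCC/C(C)=C/CC/C(C)=C/Cc1c(OCOC)cc(O)c(C(C)O)c1OCOC
F5 | step 7 | 1-[3-farnesyl-6-hydroxy-2,4-bis(methoxymethoxy)phenyl]ethanone | CC(C)=CCC/C(C)=C/CC/C(C)=C/Cc1c(OCOC)cc(O)c(C(C)=O)c1OCOC
F6 | step 7 | (E)-3-(dimethylamino)-1-[3-farnesyl-6-hydroxy-2,4-bis(methoxymethoxy)phenyl]prop-2-en-1-one | CC(C)=CCC/C(C)=C/CC/C(C)=C/Cc1c(OCOC)cc(O)c(C(=O)/C=C/N(C)C)c1OCOC
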